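**Retrosynthetic overview**

1. Target 15 ⇒ 4,6-dibromoindole 14 (C3–Br by electrophilic bromination of the N–H indole) ⇒ N-tosylindole 13 (N–S cleavage) ⇒ indolin-3-ol 12 (loss of water across C2–C3).
2. 12 ⇒ silyl triflate 5 + sulfonamido aldehyde 9, cutting N1–C7a and C3–C3a together. In the forward sense 3,5-dibromobenzyne takes up the sulfonamide nitrogen and then the aldehyde carbon, which closes ring B (the five-membered ring, the only ring made) onto ring A (the benzene ring, which arrives with both of its bromines).
3. Feature used: N1 and C3 are bonded to the neighbouring ring carbons C7a and C3a, and C3a is flanked by the C4 bromine. A nucleophile–electrophile pair adding across a 3-bromoaryne gives exactly this pattern, with the nucleophile on the carbon far from bromine and the carbanion next to it.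
4. 5 ⇒ 2,4,6-tribromophenol 1 (O-silylation, ortho Br–Li exchange with O-to-C silyl shift, O-triflation); 9 ⇒ aminoacetaldehyde dimethyl acetal 6 + tosyl chloride 7.

Key step: step 5

Assumption: aldehyde 9 is prepared directly before use and taken into step 5 dry, because its hydrate would protonate the aryl anion; the target is achiral, and the one stereocentre of 12 forms racemic and is removed in step 6.

**Route**

Step 1
Reactants: 1 2,4,6-tribromophenol
Product: 2 trimethyl(2,4,6-tribromophenoxy)silane
Conditions: (Me3Si)2NH, THF, reflux; volatiles removed in vacuo, crude ether used directly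
Reagents that add atoms: hexamethyldisilazane, C[Si](C)(C)N[Si](C)(C)C
Why: O-silylation of an acidic phenol with hexamethyldisilazane should be clean, with ammonia as the only by-product, and gives the silyl ether needed for the silyl shift in step 2.

Step 2
Reactants: 2 trimethyl(2,4,6-tribromophenoxy)silane
Product: 5 2,4-dibromo-6-(trimethylsilyl)phenyl trifluoromethanesulfonate, via aryllithium 3 (not isolated), via lithium phenoxide 4 (not isolated)
Conditions: n-BuLi (1.05 equiv), THF, −100 °C then −78 °C; Tf2O (1.2 equiv), −100 °C to rt
Reagents that add atoms: trifluoromethanesulfonic anhydride, O=S(=O)(OS(=O)(=O)C(F)(F)F)C(F)(F)F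
Why: Bromine–lithium exchange at an ortho bromine gives an aryllithium that is drained irreversibly by the 1,3 O-to-C silyl shift (retro-Brook rearrangement), while any para-lithio species can return by exchange, and O-triflation of the resulting lithium phenoxide completes the standard one-pot route to ortho-silylaryl triflates; the aryllithium has no ortho bromine, so no aryne can form at this stage.

Step 3
Reactants: 6 aminoacetaldehyde dimethyl acetal; 7 p-toluenesulfonyl chloride
Product: 8 N-(2,2-dimethoxyethyl)-4-methylbenzenesulfonamide
Conditions: Et3N, CH2Cl2, 0 °C to rt
Reagents that add atoms: none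
Why: N-sulfonylation of an unhindered primary amine is reliable, and the acetal is inert to the basic conditions.

Step 4
Reactants: 8 N-(2,2-dimethoxyethyl)-4-methylbenzenesulfonamide
Product: 9 4-methyl-N-(2-oxoethyl)benzenesulfonamide
Conditions: 2 M aq. HCl, acetone, 45 °C; extraction, MgSO4, toluene azeotrope; used at once
Reagents that add atoms: water, O
Why: Acid-catalysed acetal hydrolysis should release the aldehyde while the sulfonamide is untouched, and immediate drying and use limits hydrate formation and self-condensation.

Step 5
Reactants: 5 2,4-dibromo-6-(trimethylsilyl)phenyl trifluoromethanesulfonate; 9 4-methyl-N-(2-oxoethyl)benzenesulfonamide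
Product: 12 rac-4,6-dibromo-1-(4-methylbenzenesulfonyl)indolin-3-ol, via 3,5-dibromobenzyne 10 (not isolated), via cesium aryl anion 11 (not isolated)
Conditions: CsF (3 equiv), MeCN, rt; 5 added slowly to 9 (1.5 equiv) and CsF
Reagents that add atoms: none
Why: Fluoride attacks silicon of 5 and triflate departs to give aryne 10, and the cesium salt of sulfonamide 9 adds through nitrogen to the aryne carbon far from the flanking bromine (the former C–Si carbon), which forms N1–C7a and leaves anion 11 on the carbon between nitrogen and bromine. That anion should add at once to the tethered aldehyde in a 5-exo-trig closure (C3–C3a), completing ring B as its alkoxide, which is protonated by further sulfonamide or on work-up. The closest known reaction type is the fluoride-induced aryne insertion–annulation of N-sulfonyl alpha-amino carbonyl compounds to indolin-3-ols. The new C3 carbinol centre forms racemic because nothing chiral is present, which is acceptable since step 6 removes it. The selectivity needed is the direction of addition to the unsymmetrical aryne: the inductively withdrawing bromine beside the triple bond stabilises negative charge on the adjacent carbon and so sends nitrogen to the far carbon, while the second bromine, meta to the attacked carbon and para to the anionic one, should oppose this only weakly. Because the closure is intramolecular and five-membered, it should be faster than bromide loss from the ortho-bromoaryl anion or its intermolecular protonation, and slow addition of 5 keeps the aryne concentration low against O-arylation of the product alkoxide.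

Step 6
Reactants: 12 rac-4,6-dibromo-1-(4-methylbenzenesulfonyl)indolin-3-ol
Product: 13 4,6-dibromo-1-(4-methylbenzenesulfonyl)-1H-indole
Conditions: TsOH·H2O (10 mol %), toluene, 90 °C
Reagents that add atoms: none
Why: Acid-catalysed dehydration (ionisation of the benzylic C3–OH, then loss of a C2 proton) is driven by aromatisation to the indole, and the sulfonamide and aryl bromides are inert to these conditions.

Step 7
Reactants: 13 4,6-dibromo-1-(4-methylbenzenesulfonyl)-1H-indole
Product: 14 4,6-dibromo-1H-indole
Conditions: KOH (3 equiv), MeOH/THF/H2O, 60 °C
Reagents that add atoms: none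
Why: Nucleophilic N-desulfonylation by attack of hydroxide or methoxide at sulfur should be easy here because the dibromoindolide is a good leaving group, and aryl bromides do not react with alkoxide under these conditions.

Step 8
Reactants: 14 4,6-dibromo-1H-indole
Product: 15 3,4,6-tribromo-1H-indole
Conditions: NBS (1.0 equiv), DMF, 0 °C, dark
Reagents that add atoms: N-bromosuccinimide, BrN1C(=O)CCC1=O
Why: Electrophilic aromatic bromination of an N–H indole goes to C3, its most nucleophilic position, and one equivalent at low temperature should avoid further bromination at C2.

**Compound list**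

1 | 2,4,6-tribromophenol | Oc1c(Br)cc(Br)cc1Br | starting material
2 | trimethyl(2,4,6-tribromophenoxy)silane | C[Si](C)(C)Oc1c(Br)cc(Br)cc1Br | intermediate
3 | [3,5-dibromo-2-(trimethylsilyloxy)phenyl]lithium | [Li]c1cc(Br)cc(Br)c1O[Si](C)(C)C | intermediate
4 | lithium 2,4-dibromo-6-(trimethylsilyl)phenoxide | [Li+].[O-]c1c(Br)cc(Br)cc1[Si](C)(C)C | intermediate
5 | 2,4-dibromo-6-(trimethylsilyl)phenyl trifluoromethanesulfonate | C[Si](C)(C)c1cc(Br)cc(Br)c1OS(=O)(=O)C(F)(F)F | intermediate
6 | aminoacetaldehyde dimethyl acetal | COC(CN)OC | starting material
7 | p-toluenesulfonyl chloride | Cc1ccc(cc1)S(Cl)(=O)=O | starting material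
8 | N-(2,2-dimethoxyethyl)-4-methylbenzenesulfonamide | COC(CNS(=O)(=O)c1ccc(C)cc1)OC | intermediate
9 | 4-methyl-N-(2-oxoethyl)benzenesulfonamide | O=CCNS(=O)(=O)c1ccc(C)cc1 | intermediate
10 | 3,5-dibromobenzyne (3,5-dibromo-1,2-didehydrobenzene) | BrC1=CC(Br)=CC#C1 | intermediate
11 | cesium 2,4-dibromo-6-[N-(2-oxoethyl)-N-(4-methylbenzenesulfonyl)amino]phenide | O=CCN(S(=O)(=O)c1ccc(C)cc1)c1cc(Br)cc(Br)[c-]1.[Cs+] | intermediate
12 | rac-4,6-dibromo-1-(4-methylbenzenesulfonyl)indolin-3-ol (racemic at C3) | OC1CN(S(=O)(=O)c2ccc(C)cc2)c2cc(Br)cc(Br)c12 | intermediate
13 | 4,6-dibromo-1-(4-methylbenzenesulfonyl)-1H-indole | Cc1ccc(cc1)S(=O)(=O)n1ccc2c(Br)cc(Br)cc21 | intermediate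
14 | 4,6-dibromo-1H-indole | Brc1cc(Br)c2cc[nH]c2c1 | intermediate
15 | 3,4,6-tribromo-1H-indole | Brc1cc(Br)c2c(Br)c[nH]c2c1 | target

**Step count and risks**

Total step count: 8.
Longest linear sequence: 6 steps (steps 1, 2, 5, 6, 7, 8; the aldehyde branch through steps 3, 4, 5, 6, 7, 8 is equally long).

Steps most likely to fail:

1. Step 5. The risk is that base-induced self-condensation of the aldehyde, intermolecular protonation of the aryl anion, or its loss of bromide competes with ring closure, so that N-arylation without cyclisation or aryne oligomerisation takes over. The fallback moves the ring closure from carbanion addition to electrophilic substitution and sets out from 5 and the acetal 8. CsF in MeCN at rt should give, by plain aryne N-arylation with protonation of the aryl anion by further sulfonamide, N-(3,5-dibromophenyl)-N-(2,2-dimethoxyethyl)-4-methylbenzenesulfonamide F1; the same aryne regiochemistry places both bromines meta to nitrogen. TiCl4 in chlorobenzene at 100 °C should then ionise the acetal and close the ring by Friedel–Crafts attack on either of the two equivalent ortho carbons, with loss of methanol. This closure is slowed by the two bromines, but each is ortho or para to the reacting carbon. The fallback comes back to the route at 13.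

2. Step 2. The risk is attack of butyllithium at silicon of the aryl silyl ether instead of at bromine, exchange of a second bromine, or incomplete triflation of the hindered phenoxide in the one-pot sequence. The fallback sets out from 1 and avoids an O–Si bond during the exchange. n-BuLi (2.1 equiv) in Et2O at −78 °C should deprotonate the phenol and then exchange an ortho bromine under phenoxide direction to give lithium 2,4-dibromo-6-lithiophenoxide F2. Quenching with Me3SiCl should give [2,4-dibromo-6-(trimethylsilyl)phenoxy]trimethylsilane F3, and brief treatment with dilute HCl in THF should cleave only the silyl ether to 2,4-dibromo-6-(trimethylsilyl)phenol F4, which can be purified. Triflation with Tf2O and pyridine in CH2Cl2 at 0 °C comes back to the route at 5.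

3. Step 4. The risk is hydration and oligomerisation of the alpha-sulfonamido aldehyde during aqueous acid hydrolysis, which would carry water and condensation products into step 5. The fallback sets out from 7 and makes the aldehyde under anhydrous, neutral conditions. N-sulfonylation of allylamine with 7 (Et3N, CH2Cl2, 0 °C) should give N-allyl-4-methylbenzenesulfonamide F5, and ozonolysis (O3, CH2Cl2, −78 °C, then Me2S) should cleave the alkene, coming back to the route at 9.

**Further compounds**

F1 | step 5 | N-(3,5-dibromophenyl)-N-(2,2-dimethoxyethyl)-4-methylbenzenesulfonamide | COC(CN(c1cc(Br)cc(Br)c1)S(=O)(=O)c1ccc(C)cc1)OC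
F2 | step 2 | lithium 2,4-dibromo-6-lithiophenoxide | [Li]Oc1c(Br)cc(Br)cc1[Li]
F3 | step 2 | [2,4-dibromo-6-(trimethylsilyl)phenoxy]trimethylsilane | C[Si](C)(C)Oc1c(Br)cc(Br)cc1[Si](C)(C)C
F4 | step 2 | 2,4-dibromo-6-(trimethylsilyl)phenol | Oc1c(Br)cc(Br)cc1[Si](C)(C)C
F5 | step 4 | N-allyl-4-methylbenzenesulfonamide | C=CCNS(=O)(=O)c1ccc(C)cc1
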